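# Dictyoceratin C by radical 6-endo closure of ring B: synthesis proposal

Numbering used throughout: ring A is C1–C5 plus C10, ring B is C5–C10. C4 carries the methylidene (C11), C5 a methyl, C8 a methyl, C9 a methyl and the arylmethyl group (ArCH2), C10 a hydrogen. "Ar" is the 2-oxygenated 5-(methoxycarbonyl)phenyl ring.

## Analysis of the target

Dictyoceratin C (23) is a rearranged drimane sesquiterpenoid: a trans-decalin joined through a CH2 group on C9 to C3 of methyl 4-hydroxybenzoate. Its four stereocentres are contiguous. C5 (S, β-methyl) and C10 (S, α-hydrogen) define the trans ring fusion. C9 (R) is quaternary, with its methyl axial and β and ArCH2 equatorial and α. C8 (S) carries an equatorial β-methyl, and the C5 and C9 methyls are 1,3-diaxial on ring B.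

The sensitive groups are the exocyclic C4 methylidene, which acid moves into ring A or turns into a cation that the phenol can capture, and the free phenol para to a methyl ester. The difficulty is that two quaternary carbons (C5, C9) flank C10, that C9 sits next to the tertiary C8, and that ring B of the target holds no functional group from which these centres could be set. C9 must also tell a methyl from an ArCH2 group.

The strategy rests on one feature. The C9 methyl can be read as a methylidene plus a hydrogen atom, which makes C9 a tertiary radical. C8 is a CH(CH3) one bond away, which is the β-carbon of a propenyl ketone whose carbonyl is C6. The C8–C9 bond can therefore be formed by radical conjugate addition, and this closes ring B.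

## Retrosynthetic reasoning

**C4=C11 (23 from 21).** The methylidene is cut first and so made last, by Wittig methylenation of the C4 ketone 21. A 1,1-disubstituted alkene at C4 would compete with the C9 methylidene for hydrogen-atom transfer in the key step and would not survive acidic deprotection. C4 is therefore carried as a protected alcohol and oxidised late. The phenol is freed before the methylenation, so that no acid meets the alkene and the phenoxide 22 shields the para ester from the ylide.

**Functional-group changes (21 back to 18).** Acetal cleavage (20 to 21), oxidation (19 to 20) and silyl ether cleavage (18 to 19) change no carbon–carbon bond. They allow C4 to pass through the radical step as an inert silyl ether.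

**Removal of the C6 oxygen and the ring A alkene (18 back to 14).** The C6 carbonyl and the C2=C3 alkene of 14 are traces of how the rings were made. Only C7 can enolise, so the ketone gives a single enol triflate 16. Reduction gives the diene 17, and one hydrogenation saturates both rings to 18. No stereocentre is made or lost.

**C8–C9 (14 from 13), the key disconnection.** Cutting the bond between the quaternary C9 and the tertiary C8 opens ring B and removes both of its stereocentres and one quaternary carbon at once. The cut is placed here because a radical–alkene union tolerates the congestion of this bond better than an ionic alkylation would. It leaves the monocyclic cyclohexene 13, whose only stereochemical demand is a trans-1,2 pair (C5, C10). The forward step must deliver a hydrogen atom to the methylidene only, close 6-endo, and set C8 and C9 relative to C5 and C10.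

**C6–C7 (13 from 10 and 11).** The crotonoyl group is cut at the carbonyl. The (E)-propenyl unit 11 adds to the neopentyl aldehyde 10, and the carbinol 12 is oxidised. The E geometry that the key step needs is bought with 11.

**C4–C5 and C1–C10 (10 from 7 and 9).** Ring A is a Diels–Alder adduct. The 1-silyloxydiene 9 supplies C1–C4 with the C4 oxygen. The (E)-2-methyl enal 7 supplies C5 and C10, with the C5 methyl, C6 as the formyl group and the complete C9 arm. The E geometry of 7 becomes the trans relationship of the two arms. A chiral Lewis acid fixes the absolute configuration at C5 and C10, the only centres that must come from outside.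

**Fragments (7 from 5 and 6; 5 from 4; 4 from 2 and 3; 2 from 1; 9 from 8).** The C5=C10 bond of 7 comes from a Wittig reaction of the 2-substituted acrolein 5 with the formyl ylide 6. The C9 methylidene comes from α-methylenation of aldehyde 4. The aryl–CH2 bond comes from Heck arylation of allyl alcohol 3 with the iodide 2, the methoxymethyl ether of commercial 1. Diene 9 is the silyl dienol ether of crotonaldehyde 8.

## Alternatives that were turned down

**Alternative 1:** cation cascade on a chiral-pool drimane.
- **Disconnection:** no ring bond is cut. The C9–CH3 and C5–CH3 bonds and the C4 methylidene are traced back through 1,2-shifts to the 9-(arylmethyl)drimene A1, whose decalin and absolute configuration come from the chiral pool.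
- **Forward key step:** acid ionises C8 of A1. The 9α-hydrogen moves to C8, the 10β-methyl to C9, the 5α-hydrogen to C10 and the 4β-methyl to C5, and a proton is lost from the remaining C4 methyl. This gives the O-acetate A2, and deacetylation would give 23.
- **For:** each group migrates across the face it starts on, so all four stereocentres follow from A1. No asymmetric step is needed and the route is clearly shorter. On step economy and on the source of absolute configuration this alternative is stronger than the chosen route.
- **Against:** the cascade has many exits. The cations at C8, C9, C10 and C5 can each lose a proton or be captured by the arene or its oxygen. The last cation can lose a proton from C3 to give the more substituted ring alkene instead of the methylidene. The product alkene is itself labile under the acid that forms it.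
- **Comparison:** the position of the alkene, which is what defines 23, cannot be dictated by the substrate there. The chosen route is longer and must create its own absolute configuration. In exchange it places the methylidene without positional ambiguity, from a ketone in the last step, and makes each centre in a step with a defined transition state.

**Alternative 2:** hydroxyl-directed cyclopropanation.
- **Disconnection:** the C9 methyl is traced back to a cyclopropane CH2 spanning C8 and C9, and so to the allylic alcohol A3 with a tetrasubstituted C8=C9 alkene.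
- **Forward key step:** a zinc carbenoid held by the 7β-oxygen delivers CH2 to the β face and gives the cyclopropyl carbinol A4. Oxidation at C7, reductive cleavage of the C8–CH2 bond, deoxygenation and methylenation would follow.
- **For:** the face at C9 is fixed by intramolecular delivery. On the configuration of C9 this alternative is more secure than the rotamer-controlled radical closure of the chosen route.
- **Against:** A3 needs a tetrasubstituted alkene bearing ArCH2 inside a preformed decalin, and a 7β-hydroxyl. After the key step three operations on ring B serve only to erase the handle. C8 then depends on protonation next to a quaternary centre. The key step forms no ring of the target and only one stereocentre.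
- **Comparison:** the chosen key step forms ring B, the C8–C9 bond and two stereocentres at once from a monocyclic precursor that already carries the arene. It pays for this with a less certain C9.

**Alternative 3:** intramolecular Diels–Alder reaction.
- **Disconnection:** C5–C10 and C3–C4, back to the acyclic trienal A5.
- **Forward key step:** the C10=C1–C2=C3 diene adds across the (E)-C4=C5 enal and gives the octalin aldehyde A6 with both rings closed. The formyl carbon is C11, so reduction and dehydration would give the methylidene.
- **For:** two rings and two bonds form in one step, no carbon is added later and C6 never carries oxygen. In bond and redox economy around the key step this alternative is stronger.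
- **Against:** A5 must already hold C8 and the quaternary C9 as acyclic neighbours, which is as hard as the original problem. The dienophile is β,β-disubstituted and the diene terminus is neopentyl, so the cycloaddition would be slow. Neither the trans fusion nor the face relative to C8 and C9 is enforced.
- **Comparison:** the chosen route sets C5 and C10 first, on a simple dienophile under catalyst control. It then makes C8 and C9 inside a ring, where a chair transition state can be used.

Key step: step 9

## Remarks on the chemistry

- The C4 configuration drawn for 10 to 19 is that of endo addition (silyloxy cis to formyl). It has no bearing on 23, because C4 becomes a carbonyl carbon in step 14.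
- The carbinol carbon of 12 forms without control and is drawn without configuration. It becomes a carbonyl carbon in step 8.
- The sense of induction in step 6 is taken from the usual model of the catalyst–enal complex. If the antipode of 10 predominates, the (R)-configured catalyst is used.

## Route

Step 1
Reactants: 1 methyl 4-hydroxy-3-iodobenzoate
Product: 2 methyl 3-iodo-4-(methoxymethoxy)benzoate
Conditions: MOMCl, iPr2NEt, CH2Cl2, 0 °C to rt
Reagents that add atoms: chloromethyl methyl ether, COCCl
Why: O-alkylation of the phenoxide (Williamson type); the acetal keeps the phenol from being triflated in step 10 and from the oxidants.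

Step 2
Reactants: 2 aryl iodide; 3 allyl alcohol
Product: 4 methyl 4-(methoxymethoxy)-3-(3-oxopropyl)benzoate
Conditions: Pd(OAc)2 (cat.), Bu4NCl, NaHCO3, DMF, 50 °C
Reagents that add atoms: none
Why: Heck arylation of allyl alcohol: the aryl group adds to the terminal carbon, β-hydride elimination towards the carbinol gives the enol, and this tautomerises to the 3-arylpropanal.

Step 3
Reactants: 4 arylpropanal
Product: 5 methyl 3-(2-formylprop-2-en-1-yl)-4-(methoxymethoxy)benzoate
Conditions: CH2O (aq.), pyrrolidine (cat.), EtCO2H (cat.), iPrOH, 45 °C
Reagents that add atoms: formaldehyde, C=O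
Why: Amine-catalysed Mannich condensation followed by loss of the amine (α-methylenation of an aldehyde); the aldehyde has one enolisable position, and the new CH2 is the later C9 methyl.

Step 4
Reactants: 5 2-substituted acrolein; 6 2-(triphenyl-λ5-phosphanylidene)propanal
Product: 7 methyl 4-(methoxymethoxy)-3-[(3E)-4-methyl-2-methylidene-5-oxopent-3-en-1-yl]benzoate
Conditions: toluene, 90 °C
Reagents that add atoms: none
Why: Wittig reaction of a stabilised formyl ylide, which places the formyl group trans to the larger substituent (E); the product is α-branched and conjugated and reacts with the ylide more slowly than 5.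

Step 5
Reactants: 8 crotonaldehyde
Product: 9 (E)-(buta-1,3-dien-1-yloxy)(tert-butyl)dimethylsilane
Conditions: TBSOTf, Et3N, Et2O, 0 °C to rt
Reagents that add atoms: tert-butyldimethylsilyl trifluoromethanesulfonate, CC(C)(C)[Si](C)(C)OS(=O)(=O)C(F)(F)F
Why: O-silylation of the enal and γ-deprotonation by the amine (silyl dienol ether formation) give the (E)-1-silyloxydiene.

Step 6
Reactants: 7 dienal; 9 silyloxydiene
Product: 10 methyl 3-{2-[(1S,5R,6S)-5-{[tert-butyl(dimethyl)silyl]oxy}-6-formyl-6-methylcyclohex-3-en-1-yl]prop-2-en-1-yl}-4-(methoxymethoxy)benzoate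
Conditions: (S)-3,3-diphenyl-1-(o-tolyl)tetrahydro-1H,3H-pyrrolo[1,2-c][1,3,2]oxazaborole·HNTf2 (15 mol %), CH2Cl2, −78 to −40 °C
Reagents that add atoms: none
Why: Catalytic enantioselective Diels–Alder reaction of an α-substituted enal on a chiral cationic oxazaborolidine: the free terminus of 9 bonds to the β-carbon C10 and the oxygen-bearing terminus to C5 (ortho rule), and the suprafacial addition turns the E geometry of 7 into the trans relationship of the C5 formyl group and the C10 arm. The bound s-trans enal lies over one phenyl group of the catalyst, so 9 adds to the Re face of C5, which sets C5 (S) and C10 (S), and endo approach of the formyl group puts the silyloxy group cis to it. The second alkene of 7 is twisted out of conjugation by allylic strain with the C5 methyl and is not activated, so only C5=C10 reacts.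

Step 7
Reactants: 10 aldehyde; 11 (E)-1-bromoprop-1-ene
Product: 12 methyl 3-{2-[(1S,5R,6R)-5-{[tert-butyl(dimethyl)silyl]oxy}-6-[(2E)-1-hydroxybut-2-en-1-yl]-6-methylcyclohex-3-en-1-yl]prop-2-en-1-yl}-4-(methoxymethoxy)benzoate (both carbinol epimers)
Conditions: CrCl2, NiCl2 (cat.), DMF, rt
Reagents that add atoms: none
Why: Nozaki–Hiyama–Kishi addition: the alkenylchromium reagent forms with retention of the E geometry and adds only to the aldehyde, so the methyl ester is untouched; the carbinol configuration is irrelevant.

Step 8
Reactants: 12 allylic alcohol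
Product: 13 methyl 3-{2-[(1S,5R,6S)-6-[(2E)-but-2-enoyl]-5-{[tert-butyl(dimethyl)silyl]oxy}-6-methylcyclohex-3-en-1-yl]prop-2-en-1-yl}-4-(methoxymethoxy)benzoate
Conditions: Dess–Martin periodinane, CH2Cl2, 0 °C to rt
Reagents that add atoms: none
Why: Dess–Martin oxidation of a secondary allylic alcohol under near-neutral conditions; the E alkene and the silyl and acetal groups are not affected.

Step 9
Reactants: 13 crotonoyl cyclohexene
Product: 14 methyl 3-{[(1R,2S,4aS,5R,8aS)-5-{[tert-butyl(dimethyl)silyl]oxy}-1,2,4a-trimethyl-4-oxo-1,2,3,4,4a,5,8,8a-octahydronaphthalen-1-yl]methyl}-4-(methoxymethoxy)benzoate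
Conditions: Fe(acac)3 (cat.), PhSiH3, EtOH/(CH2OH)2, 60 °C
Reagents that add atoms: none
Why: An iron hydride formed from Fe(acac)3, PhSiH3 and ethanol transfers a hydrogen atom to the CH2 terminus of the 1,1-disubstituted alkene, which creates the C9 methyl and a tertiary C9 radical; the cis-disubstituted C2=C3 alkene and the electron-poor enone accept hydrogen atoms far more slowly, and this is the chemoselectivity the step needs. The nucleophilic radical adds to the β-carbon C8 of the (E)-propenyl ketone, and the C7 α-keto radical is reduced to the iron enolate and protonated by ethanol; the closest known reaction type is the iron-hydride-initiated reductive coupling of an unactivated alkene with an enone (Giese-type addition), used here intramolecularly. Ring B closes in the 6-endo-trig mode with the C6 carbonyl inside the ring, because attack at C7 (5-exo) would oppose the polarity of the enone and give an unstabilised secondary radical. The two arms are trans on ring A and both equatorial in the half-chair that keeps the C5 methyl axial, so the new ring can only be trans-fused and closes through a chair. In that chair the E geometry keeps the C8 methyl anti to C6 and therefore equatorial, which sets C8 (S, β-methyl); this centre cannot be corrected later and must come from the transition state. C9 is set by the rotamer about C10–C9 of the planar radical: the substituent that becomes axial lies beside the quaternary C5 and its axial methyl and the one that becomes equatorial lies beside C10–H, so the smaller CH3 is expected inside and ArCH2 outside, which gives C9 (R). This second control rests on a modest difference in size and is the less secure of the two.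

Step 10
Reactants: 14 octalinone
Product: 16 methyl 3-{[(1R,2S,4aS,5R,8aS)-5-{[tert-butyl(dimethyl)silyl]oxy}-1,2,4a-trimethyl-4-{[(trifluoromethyl)sulfonyl]oxy}-1,2,4a,5,8,8a-hexahydronaphthalen-1-yl]methyl}-4-(methoxymethoxy)benzoate, via potassium C6-enolate 15 (not isolated)
Conditions: KHMDS, THF, −78 °C; then PhNTf2, −78 to 0 °C
Reagents that add atoms: N-phenylbis(trifluoromethanesulfonimide), O=S(=O)(N(c1ccccc1)S(=O)(=O)C(F)(F)F)C(F)(F)F
Why: Only C7 carries α-hydrogens (C5 is quaternary), so enolisation gives a single enolate, which is O-sulfonylated (enol triflate formation).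

Step 11
Reactants: 16 enol triflate
Product: 17 methyl 3-{[(1R,2S,4aS,5R,8aS)-5-{[tert-butyl(dimethyl)silyl]oxy}-1,2,4a-trimethyl-1,2,4a,5,8,8a-hexahydronaphthalen-1-yl]methyl}-4-(methoxymethoxy)benzoate
Conditions: Pd(OAc)2 (cat.), PPh3, Bu3N, HCO2H, DMF, 60 °C
Reagents that add atoms: none
Why: Palladium-catalysed formate reduction of an enol triflate: oxidative addition to zerovalent palladium, exchange for formate, loss of CO2 to a palladium hydride and reductive elimination replace C–O by C–H, which removes the C6 oxygen.

Step 12
Reactants: 17 diene
Product: 18 methyl 3-{[(1R,2S,4aS,5R,8aS)-5-{[tert-butyl(dimethyl)silyl]oxy}-1,2,4a-trimethyldecahydronaphthalen-1-yl]methyl}-4-(methoxymethoxy)benzoate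
Conditions: H2 (1–3 atm), PtO2 (cat.), EtOAc, rt
Reagents that add atoms: none
Why: Heterogeneous hydrogenation of two cis-disubstituted ring alkenes (C2=C3 and C6=C7), which creates no stereocentre; platinum is chosen because it isomerises alkenes less than palladium and does not readily cleave the allylic C–O bond.

Step 13
Reactants: 18 silyl ether
Product: 19 methyl 3-{[(1R,2S,4aS,5R,8aS)-5-hydroxy-1,2,4a-trimethyldecahydronaphthalen-1-yl]methyl}-4-(methoxymethoxy)benzoate
Conditions: HF·pyridine, pyridine, THF, 0 °C to rt
Reagents that add atoms: none
Why: Fluoride cleavage of the hindered secondary silyl ether through the strong Si–F bond; the buffered, non-nucleophilic medium leaves the methyl ester and the aryl acetal alone.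

Step 14
Reactants: 19 alcohol
Product: 20 methyl 4-(methoxymethoxy)-3-{[(1R,2S,4aS,8aS)-1,2,4a-trimethyl-5-oxodecahydronaphthalen-1-yl]methyl}benzoate
Conditions: Dess–Martin periodinane, CH2Cl2, rt
Reagents that add atoms: none
Why: Dess–Martin oxidation of a hindered secondary alcohol; C4 becomes the carbonyl carbon needed for the methylidene, and its configuration no longer matters.

Step 15
Reactants: 20 ketone
Product: 21 methyl 4-hydroxy-3-{[(1R,2S,4aS,8aS)-1,2,4a-trimethyl-5-oxodecahydronaphthalen-1-yl]methyl}benzoate
Conditions: HCl (aq.), MeOH, 40 °C
Reagents that add atoms: none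
Why: Acid-catalysed acetal exchange with methanol frees the phenol; it is done now, while the molecule holds no acid-sensitive alkene, and the methyl ester is stable in methanol.

Step 16
Reactants: 21 keto phenol
Product: 23 dictyoceratin C, methyl 4-hydroxy-3-{[(1R,2S,4aS,8aS)-1,2,4a-trimethyl-5-methylidenedecahydronaphthalen-1-yl]methyl}benzoate, via potassium phenoxide 22 (not isolated)
Conditions: KOtBu (1 equiv), THF, 0 °C; then Ph3P=CH2 (excess, from Ph3PCH3Br, KOtBu), THF, 65 °C; then AcOH
Reagents that add atoms: methyltriphenylphosphonium bromide, C[P+](c1ccccc1)(c1ccccc1)c1ccccc1.[Br-]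
Why: Wittig methylenation of the C4 ketone with excess non-stabilised ylide at raised temperature, as ketones beside a quaternary carbon require; the phenoxide para to the ester makes the ester a poor electrophile, so the ylide attacks only the ketone, and no stereocentre is touched.

## Compound list

1 | methyl 4-hydroxy-3-iodobenzoate | COC(=O)c1ccc(O)c(I)c1 | starting material
2 | methyl 3-iodo-4-(methoxymethoxy)benzoate | COCOc1ccc(C(=O)OC)cc1I | intermediate
3 | allyl alcohol (prop-2-en-1-ol) | C=CCO | starting material
4 | methyl 4-(methoxymethoxy)-3-(3-oxopropyl)benzoate | COCOc1ccc(C(=O)OC)cc1CCC=O | intermediate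
5 | methyl 3-(2-formylprop-2-en-1-yl)-4-(methoxymethoxy)benzoate | COCOc1ccc(C(=O)OC)cc1CC(=C)C=O | intermediate
6 | 2-(triphenyl-λ5-phosphanylidene)propanal | CC(C=O)=P(c1ccccc1)(c1ccccc1)c1ccccc1 | starting material
7 | methyl 4-(methoxymethoxy)-3-[(3E)-4-methyl-2-methylidene-5-oxopent-3-en-1-yl]benzoate | O=C/C(C)=C/C(=C)Cc1cc(C(=O)OC)ccc1OCOC | intermediate
8 | crotonaldehyde, (E)-but-2-enal | C/C=C/C=O | starting material
9 | (E)-(buta-1,3-dien-1-yloxy)(tert-butyl)dimethylsilane | C=C/C=C/O[Si](C)(C)C(C)(C)C | intermediate
10 | methyl 3-{2-[(1S,5R,6S)-5-{[tert-butyl(dimethyl)silyl]oxy}-6-formyl-6-methylcyclohex-3-en-1-yl]prop-2-en-1-yl}-4-(methoxymethoxy)benzoate (C4 α-OSi, C5 β-CH3, C10 α-H) | C=C(Cc1cc(C(=O)OC)ccc1OCOC)[C@@H]1CC=C[C@@H](O[Si](C)(C)C(C)(C)C)[C@@]1(C)C=O | intermediate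
11 | (E)-1-bromoprop-1-ene | C/C=C/Br | starting material
12 | methyl 3-{2-[(1S,5R,6R)-5-{[tert-butyl(dimethyl)silyl]oxy}-6-[(2E)-1-hydroxybut-2-en-1-yl]-6-methylcyclohex-3-en-1-yl]prop-2-en-1-yl}-4-(methoxymethoxy)benzoate, both carbinol epimers | C=C(Cc1cc(C(=O)OC)ccc1OCOC)[C@@H]1CC=C[C@@H](O[Si](C)(C)C(C)(C)C)[C@@]1(C)C(O)/C=C/C | intermediate
13 | methyl 3-{2-[(1S,5R,6S)-6-[(2E)-but-2-enoyl]-5-{[tert-butyl(dimethyl)silyl]oxy}-6-methylcyclohex-3-en-1-yl]prop-2-en-1-yl}-4-(methoxymethoxy)benzoate | C=C(Cc1cc(C(=O)OC)ccc1OCOC)[C@@H]1CC=C[C@@H](O[Si](C)(C)C(C)(C)C)[C@@]1(C)C(=O)/C=C/C | intermediate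
14 | methyl 3-{[(1R,2S,4aS,5R,8aS)-5-{[tert-butyl(dimethyl)silyl]oxy}-1,2,4a-trimethyl-4-oxo-1,2,3,4,4a,5,8,8a-octahydronaphthalen-1-yl]methyl}-4-(methoxymethoxy)benzoate | CC(C)(C)[Si](C)(C)O[C@@H]1C=CC[C@H]2[C@](C)(Cc3cc(C(=O)OC)ccc3OCOC)[C@@H](C)CC(=O)[C@]12C | intermediate
15 | potassium C6-enolate of 14 | CC(C)(C)[Si](C)(C)O[C@@H]1C=CC[C@H]2[C@](C)(Cc3cc(C(=O)OC)ccc3OCOC)[C@@H](C)C=C([O-])[C@]12C.[K+] | intermediate
16 | methyl 3-{[(1R,2S,4aS,5R,8aS)-5-{[tert-butyl(dimethyl)silyl]oxy}-1,2,4a-trimethyl-4-{[(trifluoromethyl)sulfonyl]oxy}-1,2,4a,5,8,8a-hexahydronaphthalen-1-yl]methyl}-4-(methoxymethoxy)benzoate | CC(C)(C)[Si](C)(C)O[C@@H]1C=CC[C@H]2[C@](C)(Cc3cc(C(=O)OC)ccc3OCOC)[C@@H](C)C=C(OS(=O)(=O)C(F)(F)F)[C@]12C | intermediate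
17 | methyl 3-{[(1R,2S,4aS,5R,8aS)-5-{[tert-butyl(dimethyl)silyl]oxy}-1,2,4a-trimethyl-1,2,4a,5,8,8a-hexahydronaphthalen-1-yl]methyl}-4-(methoxymethoxy)benzoate | CC(C)(C)[Si](C)(C)O[C@@H]1C=CC[C@H]2[C@](C)(Cc3cc(C(=O)OC)ccc3OCOC)[C@@H](C)C=C[C@]12C | intermediate
18 | methyl 3-{[(1R,2S,4aS,5R,8aS)-5-{[tert-butyl(dimethyl)silyl]oxy}-1,2,4a-trimethyldecahydronaphthalen-1-yl]methyl}-4-(methoxymethoxy)benzoate | CC(C)(C)[Si](C)(C)O[C@@H]1CCC[C@H]2[C@](C)(Cc3cc(C(=O)OC)ccc3OCOC)[C@@H](C)CC[C@]12C | intermediate
19 | methyl 3-{[(1R,2S,4aS,5R,8aS)-5-hydroxy-1,2,4a-trimethyldecahydronaphthalen-1-yl]methyl}-4-(methoxymethoxy)benzoate | O[C@@H]1CCC[C@H]2[C@](C)(Cc3cc(C(=O)OC)ccc3OCOC)[C@@H](C)CC[C@]12C | intermediate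
20 | methyl 4-(methoxymethoxy)-3-{[(1R,2S,4aS,8aS)-1,2,4a-trimethyl-5-oxodecahydronaphthalen-1-yl]methyl}benzoate | O=C1CCC[C@H]2[C@](C)(Cc3cc(C(=O)OC)ccc3OCOC)[C@@H](C)CC[C@]12C | intermediate
21 | methyl 4-hydroxy-3-{[(1R,2S,4aS,8aS)-1,2,4a-trimethyl-5-oxodecahydronaphthalen-1-yl]methyl}benzoate | O=C1CCC[C@H]2[C@](C)(Cc3cc(C(=O)OC)ccc3O)[C@@H](C)CC[C@]12C | intermediate
22 | potassium phenoxide of 21 | O=C1CCC[C@H]2[C@](C)(Cc3cc(C(=O)OC)ccc3[O-])[C@@H](C)CC[C@]12C.[K+] | intermediate
23 | dictyoceratin C, methyl 4-hydroxy-3-{[(1R,2S,4aS,8aS)-1,2,4a-trimethyl-5-methylidenedecahydronaphthalen-1-yl]methyl}benzoate | C=C1CCC[C@H]2[C@](C)(Cc3cc(C(=O)OC)ccc3O)[C@@H](C)CC[C@]12C | target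

## Step count and least certain steps

Total: 16 steps. Longest linear sequence: 15 steps (steps 1–4 and 6–16, from 1). Step 5 is a one-step side branch.

**Step 9 (key step).**
- What may go wrong: the tertiary C9 radical may be diverted before ring closure, by reduction to the saturated side chain or by back-transfer of a hydrogen atom that isomerises the alkene. The C8–C9 bond joins a quaternary to a tertiary carbon on a β-substituted acceptor, so closure is slow compared with these processes in a medium that holds a metal hydride.
- Second uncertainty: facial control at the planar C9 radical may be incomplete, since CH3 and ArCH2 differ only moderately. The fallback does not remove this.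
- Fallback, setting out from 12 and returning at 14: Mukaiyama hydration of the methylidene of 12 (Co(acac)2, PhSiH3, O2) gives the C9 tertiary alcohol F1. Dess–Martin oxidation of its secondary allylic hydroxyl gives the hydroxy enone F2. Acylation with methyl chlorooxoacetate gives the methyl oxalate F3, and one equivalent of aqueous CsOH converts it into the cesium oxalate F4. Visible-light irradiation of F4 with Ir[dF(CF3)ppy]2(dtbbpy)PF6 in wet DME/DMF releases two molecules of CO2 and the same C9 radical, which closes to 14. No hydride donor is present, so the slow cyclisation has no reductive competitor.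

**Step 6.**
- What may go wrong: enantiocontrol may be lost through an achiral background reaction. Silyl transfer from 9 to the triflimide would give a silyl Lewis acid that catalyses the cycloaddition without the chiral ligand. The silyl dienol ether may also add to the activated aldehyde in a Mukaiyama-type process instead of cycloadding. The sense of induction for this trisubstituted enal is inferred from a model.
- Fallback, setting out from 7 and 9 and returning at 10: heating 7 with 9 in toluene without catalyst gives 10 together with its enantiomer F5 as the racemate. Condensation with (1R,2R)-N,N'-dimethyl-1,2-diphenylethane-1,2-diamine gives the diastereomeric imidazolidine of 10 F6 and the imidazolidine of the enantiomer F7, which are separated by chromatography. Mild aqueous acid hydrolysis of F6 returns enantiopure 10.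

**Step 12.**
- What may go wrong: the C6=C7 double bond may migrate towards C8 on the metal surface before hydrogen is added, which would erase the C8 configuration. Reduction of this alkene beside the quaternary C5 may also be slow.
- Fallback, setting out from 14 and returning at 18: hydrogenation of the unhindered C2=C3 alkene of 14 (H2, PtO2) gives the saturated ketone F8. NaBH4 reduces it to the C6 alcohol F9. NaH, CS2 and MeI give the S-methyl xanthate F10, and Bu3SnH with AIBN (Barton–McCombie deoxygenation) gives 18. No alkene is ever placed next to C8.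

**Step 16.**
- What may go wrong: the basic ylide may enolise the C4 ketone instead of adding to it, because the carbonyl is flanked by the quaternary C5. If deprotonation of the phenol is incomplete, the ylide may attack the ester.
- Fallback, setting out from 21 and returning at 23: the organocerium reagent from Me3SiCH2Li and CeCl3, which is nucleophilic but barely basic, adds to the ketone of 21 and gives the β-hydroxysilane F11. Treatment with KH eliminates the silanolate (Peterson olefination) and gives 23.

## Further compounds

F1 | step 9 | C9 tertiary alcohol from hydration of 12 (diol, epimers at C9 and at the carbinol carbon) | CC(O)(Cc1cc(C(=O)OC)ccc1OCOC)[C@@H]1CC=C[C@@H](O[Si](C)(C)C(C)(C)C)[C@@]1(C)C(O)/C=C/C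
F2 | step 9 | C9-hydroxy crotonoyl cyclohexene (hydroxy enone, epimers at C9) | CC(O)(Cc1cc(C(=O)OC)ccc1OCOC)[C@@H]1CC=C[C@@H](O[Si](C)(C)C(C)(C)C)[C@@]1(C)C(=O)/C=C/C
F3 | step 9 | methyl oxalate of F2 | CC(OC(=O)C(=O)OC)(Cc1cc(C(=O)OC)ccc1OCOC)[C@@H]1CC=C[C@@H](O[Si](C)(C)C(C)(C)C)[C@@]1(C)C(=O)/C=C/C
F4 | step 9 | cesium oxalate of F2 | CC(OC(=O)C(=O)[O-])(Cc1cc(C(=O)OC)ccc1OCOC)[C@@H]1CC=C[C@@H](O[Si](C)(C)C(C)(C)C)[C@@]1(C)C(=O)/C=C/C.[Cs+]
F5 | step 6 | enantiomer of 10 | C=C(Cc1cc(C(=O)OC)ccc1OCOC)[C@H]1CC=C[C@H](O[Si](C)(C)C(C)(C)C)[C@]1(C)C=O
F6 | step 6 | (4R,5R)-1,3-dimethyl-4,5-diphenylimidazolidin-2-yl derivative of 10 (aminal at the formyl carbon) | C=C(Cc1cc(C(=O)OC)ccc1OCOC)[C@@H]1CC=C[C@@H](O[Si](C)(C)C(C)(C)C)[C@@]1(C)C1N(C)[C@H](c2ccccc2)[C@@H](c2ccccc2)N1C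
F7 | step 6 | (4R,5R)-1,3-dimethyl-4,5-diphenylimidazolidin-2-yl derivative of F5 | C=C(Cc1cc(C(=O)OC)ccc1OCOC)[C@H]1CC=C[C@H](O[Si](C)(C)C(C)(C)C)[C@]1(C)C1N(C)[C@H](c2ccccc2)[C@@H](c2ccccc2)N1C
F8 | step 12 | 2,3-dihydro derivative of 14 (saturated C6 ketone) | CC(C)(C)[Si](C)(C)O[C@@H]1CCC[C@H]2[C@](C)(Cc3cc(C(=O)OC)ccc3OCOC)[C@@H](C)CC(=O)[C@]12C
F9 | step 12 | C6 alcohol from F8 (either epimer) | CC(C)(C)[Si](C)(C)O[C@@H]1CCC[C@H]2[C@](C)(Cc3cc(C(=O)OC)ccc3OCOC)[C@@H](C)CC(O)[C@]12C
F10 | step 12 | O-alkyl S-methyl xanthate of F9 | CC(C)(C)[Si](C)(C)O[C@@H]1CCC[C@H]2[C@](C)(Cc3cc(C(=O)OC)ccc3OCOC)[C@@H](C)CC(OC(=S)SC)[C@]12C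
F11 | step 16 | C4 tertiary alcohol bearing CH2SiMe3 (β-hydroxysilane from 21, either C4 epimer) | C[Si](C)(C)CC1(O)CCC[C@H]2[C@](C)(Cc3cc(C(=O)OC)ccc3O)[C@@H](C)CC[C@]12C
A1 | alternative 1 | 9-(arylmethyl)drim-8(12)-ene, aryl = 2-acetoxy-5-(methoxycarbonyl)phenyl (5α-H, 9α-H, 10β-CH3) | C=C1CC[C@H]2C(C)(C)CCC[C@]2(C)[C@H]1Cc1cc(C(=O)OC)ccc1OC(C)=O
A2 | alternative 1 | dictyoceratin C O-acetate | C=C1CCC[C@H]2[C@](C)(Cc3cc(C(=O)OC)ccc3OC(C)=O)[C@@H](C)CC[C@]12C
A3 | alternative 2 | 7β-hydroxy C8=C9 alkene with C4 dioxolane (allylic alcohol) | O1CCOC12CCC[C@H]3C(Cc4cc(C(=O)OC)ccc4OCOC)=C(C)[C@@H](O)C[C@]23C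
A4 | alternative 2 | β-face cyclopropyl carbinol | O1CCOC12CCC[C@H]3[C@@]4(Cc5cc(C(=O)OC)ccc5OCOC)C[C@@]4(C)[C@@H](O)C[C@]23C
A5 | alternative 3 | acyclic trienal with C8 and C9 in place | C=C/C=C/[C@](C)(Cc1cc(C(=O)OC)ccc1OCOC)[C@@H](C)CC/C(C)=C/C=O
A6 | alternative 3 | trans-octalin 4-carbaldehyde | O=C[C@H]1CC=C[C@H]2[C@](C)(Cc3cc(C(=O)OC)ccc3OCOC)[C@@H](C)CC[C@]12C
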